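How much side product B stands at the end of the flask, and does target appear if it is left for a very long time?

| flask | substrate | reagent | remark | time |
|---|---|---|---|---|
| spring | 0.0010 M | 2 mM (fed, over 5.0 s) | run made earlier; the fed solution adds 0.50 times the starting volume |  |
| dusk | 0.0010 M | 3 mM (fed, over 5.0 s) | run made earlier; the fed solution adds 0.50 times the starting volume |  |
| summer | 0.0020 M | 4 mM (fed, over 5.0 s) | run made earlier; the fed solution adds 0.50 times the starting volume |  |
| flask | 0.0010 M | 4.00 mM (fed, over 5.0 s) | the fed solution adds 0.50 times the starting volume | 30 min |

| run | time / min | side product B / % | target / % | substrate / % |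
|---|---|---|---|---|
| spring | 1.50 | 78.3 | 0 | 2.1 |
| spring | 5.00 | 78.9 | 1.5 | 0 |
| spring | 8.00 | 78.2 | 0 | 0.8 |
| spring | 12.0 | 77.4 | 0 | 0 |
| spring | 20.0 | 79.4 | 0.1 | 1.5 |
| spring | 25.0 | 78.2 | 0 | 0 |
| spring | 30.0 | 78.9 | 0.4 | 0 |
| dusk | 2.50 | 76.2 | 0.9 | 1.6 |
| dusk | 4.00 | 76.1 | 1.6 | 0 |
| dusk | 6.00 | 75.8 | 0 | 0 |
| dusk | 8.00 | 76.4 | 0.3 | 1.0 |
| dusk | 12.0 | 77.2 | 0.4 | 1.3 |
| dusk | 20.0 | 75.2 | 0 | 0 |
| dusk | 30.0 | 75.6 | 0 | 0.3 |
| summer | 6.00 | 81.7 | 0.6 | 0 |
| summer | 12.0 | 84.4 | 0 | 0 |
| summer | 20.0 | 83.3 | 0.8 | 0.1 |
| summer | 25.0 | 82.4 | 0 | 0 |
| summer | 30.0 | 83.3 | 2.2 | 1.9 |

(scatter of a reading: 1 percentage point)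

- how much side product B there is at 30 min, in percent of the substrate charged
- amount of target if the flask were left three thousand times as long, in percent of the substrate charged

- a species is counted by the substrate in it: one side product B counts as two
- charges are per starting volume, the dose included; the dosed solution carries all of it
- the numbers in the tables scatter with a standard deviation of 1 percentage point

In the spring run, substrate reads 2.1% at the first sample and side product B stays flat, so the split appears to be made early. Averaged over each run, side product B leaves a gap to the charge of 21.5% in spring, 23.9% in dusk and 17.0% in summer.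

Suppose reagent turns substrate into an intermediate, which then takes a second substrate to side product B. Dividing the two rates removes substrate and time, leaving a selectivity factor that follows intermediate over reagent present. If substrate is consumed inside a steady dose of fixed length, the reagent standing meanwhile scales with the square root of its charge. The load is therefore substrate charge over the square root of reagent charge, scaled to spring: 0.816 for dusk, 1.41 for summer and 0.707 for the flask.

The gap should follow a power of the load, and two routes give that power. The reagent step from spring to dusk gives 0.521, which puts the flask's gap at 25.8%. The substrate step from spring to summer gives 0.685 and 27.3%. The two routes part by 1.5 points, and the reagent step rests on a gap difference of 2.4 points, smaller than the 4.5 points of the substrate step. The widest span in load, dusk to summer, therefore gives the load exponent 0.624. This reckoning puts the flask's gap at 26.2% and side product B at 73.8%. The last target readings of spring, dusk and summer are 0.4%, 0% and 2.2% at a scatter of 1 point, and side product B stays flat, so this reckoning expects target near zero in the flask, left long as well.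

The forecast gives 73% of side product B (70.5% to 75.5%), close to this reckoning. For target it gives 26.5% (15% to 30%), “though that conversion is an assumption”, and there the two differ.

The flask gives 73.1% of side product B and, left very long, 0% of target. Its gap is side product A, 26.9% at 30.0 min, beside 0% of target. The load exponent had placed that gap at 26.2%, against 26.9% in the flask.

    substrate + reagent → target + by-product (k = 1130 /M/s)
    target + by-product → side product A (k = 315 /M/s)
    substrate + target → side product B (k = 3710 /M/s)

A neighbour flask, like the flask but with 2.5 × 10⁻⁴ M of substrate, has a load of 0.177. Starting from the flask's gap, the load exponent gives a gap of 63.9% there, so 36.1% of side product B. The computed neighbour flask holds 40.2% of side product B and 59.8% of side product A.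

(The earlier runs and the new flask were generated by integration with constants of no real substance, noise included.)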